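Remarks on the chemistry (assumptions, one line each):
- Ring compounds are named on the germacrane skeleton: ring C1–C10, C11(=C13)–C12 on C7, C14 on C10, C15 on C4; the same atom labels are used for the cyclohexene precursors, and the ring-cis C1=C10 bond is called "ring-cis" throughout.
- The target is taken as 4R,5R,6S,7R,8R,9S with a (2R,3R) side chain; the precursor 22 (5S,6R, arms trans) passes through the chair transition state to 6R,7S in 25, which is the 6S,7R pattern of 43, so both key-step structures are consistent with the target.
- The C10 handle carried into the organolithium addition is an enol triflate and not an iodide, because electrophilic iodination of an enone cannot be done in the presence of the enol ether arm.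
- The hydroxylation at C8 uses the sodium amide base without crown ether, so its enolate 26 is the sodium salt, a species distinct from the crown-separated potassium enolate 24 of the rearrangement.
- It is assumed that the enantiomeric purity from step 2 is raised, if needed, by crystallisation of the semicarbazone of 4; any residual minor enantiomer becomes a separable diastereomer once enantiopure 32 is attached in step 20.

## Structural features

The target is a germacranolide: a ten-membered carbocycle (C1–C10) with a trans-fused α-methylene-γ-butyrolactone across C6–C7 (oxygen on C6, C11 on C7, exocyclic C13). A trisubstituted epoxide is fused at C4–C5 (C4 quaternary, bearing C15), and the one remaining ring olefin, C1=C10, is ring-cis and conjugated with the C14 methyl ester. Six stereocentres are contiguous from C4 to C9; C8 and C9 carry two different esters on the same ring face, an acetate on C9 and a (2R,3R)-3-chloro-2-hydroxy-2-methylbutanoate on C8, which adds two more centres. Fragile points are the exo-methylene lactone and the enoate (Michael acceptors), the epoxide (acid), the vicinal diester (acyl migration under base) and the tertiary β-chloro alcohol, which recloses to an epoxide with base. The real difficulty is the medium ring with defined olefin geometry combined with relative and absolute control of six ring centres in a conformationally mobile system. The key step exploits two features: C9, C10, C1, C2, C3 and C4 can be folded back into a cyclohexene in which the cis C10=C1 bond is trivial, and C4=C5 stands 1,5 to an enolised C8=C9. A [3,3] shift therefore makes C6–C7, breaks C4–C9 and delivers the ten-membered ring with C6 and C7 set.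

## Logic of the disconnections

43 ⇒ 42. The two C–O bonds of the epoxide are cut. The epoxide is the most acid-sensitive group, and C4=C5 is the only electron-rich olefin of 42, so it can be oxidised last. This removes two stereocentres. The forward step must select the outer face of the trans olefin in the lactone-locked ring.

42 ⇒ 39. The lactone C12–O6 bond is cut and C12 returned to the alcohol level. The exo-methylene lactone is a Michael acceptor and is best made late from a 2-methylene-1,4-diol. The forward oxidation must prefer the primary allylic alcohol over the secondary allylic C6 hydroxyl, and O8 must already be acylated so that no 8,12-lactone can form.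

39 ⇒ 38. Both O–benzyl bonds are cut. Giving C6 and C12 the same ether allows one oxidative deprotection. The forward step must stay neutral enough for the diester and the chlorohydrin.

38 ⇒ 37 ⇒ 36. The acetyl C–O bond on O9 and then the C9–H bond are cut, which returns C9 to the ketone left by ring formation. The forward reduction must be 1,2-selective on a doubly activated enone and deliver hydride to the outer face.

36 ⇒ 27 + 32. The ester C–O bond on O8 is cut, which makes the route convergent and keeps the chlorohydrin out of all earlier steps. The forward acylation joins a hindered α-ketol and a hindered acid with a free tertiary hydroxyl, without a base that could epimerise C8.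

27 ⇒ 25. The C8–O bond is cut, because the enolate of 25 is the natural site for oxygen. The forward step needs α′-regioselective enolisation and attack on the outer face.

25 ⇒ 22. C6–C7 is cut and C4–C9 re-joined (retro oxy-Cope). The ten-membered ring, the trans C4=C5 bond and the C6/C7 pair collapse to a cyclohexenol with two stereocentres and two E olefins. The forward step demands trans arms, E geometry in both, and a chair transition state.

22 ⇒ 21. The C10–C14 bond is cut (carbonylation). The enoate cannot be present during the organolithium addition, so C10 carries a leaving group that survives that addition.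

21 ⇒ 14 + 19. The C8–C9 bond is cut, which is convergent. The forward addition must occur anti to the alkenyl arm on C4.

19 ⇒ 17 + 18 and 17 ⇒ 15 + 16. The C7–C11 bond and one O–benzyl bond are cut, giving three commercial pieces. The forward coupling must keep the E geometry and stop at mono-coupling.

14 ⇒ 13 ⇒ 12 ⇒ 10. The O–S bond and then the C10–O bond are cut. An enol triflate of the 1,2-dione is reached with base and mild oxidants only. The quaternary C4 guarantees that C10 is the only enolisable position.

10 ⇒ 8 + 9. The enol ether C6–O bond is cut. A stereoretentive copper coupling takes the E geometry from 8.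

8 ⇒ 7 ⇒ 5 ⇒ 4. The C5=C6 bond is cut, then the propenyl olefin, then the olefin is shifted back to allyl. Allyl is what the asymmetric alkylation delivers, so one carbon has to be excised. The forward olefination must be E-selective and must spare the ketone.

4 ⇒ 2 + 3 ⇒ 1. The allyl–C4 bond is cut. One catalytic enantioselective alkylation sets C4, from which every other ring centre is relayed.

32 ⇒ 31 ⇒ 30 ⇒ 29 ⇒ 28. The C3′–Cl bond, the acid oxidation level and the epoxide C–O bonds are cut. The Z olefin of 28 with anti addition of O and Cl gives the 2R,3R pattern. The forward epoxidation must be enantioselective and the chloride opening must occur at C3′ with inversion.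

## Other disconnections considered

Alternative 1: The cut is at the C8–O and C9–O bonds. In the forward direction a Rieske arene dioxygenase (toluene dioxygenase in whole cells) would add O2 across the ring edge next to iodine in 1-bromo-4-iodobenzene A1, giving the cis-dihydrodiol A2.
- In favour: two adjacent carbinol centres of defined absolute configuration, with the same-face relationship that O8 and O9 have in 43, would come in one step from an achiral arene. The iodoalkene next to one carbinol is a ready precursor of the C10=C1 enoate (carbonylation as in step 13), and bromine marks the other end for C–C coupling.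
- Against: the six-membered ring of A2 is not a ring of 43 and would have to be opened again. The sense and level of selectivity depend on the enzyme telling bromine from iodine. The diene is prone to rearomatisation by loss of water and to dimerisation. C4–C7, the lactone and the ten-membered ring stay unsolved, and the two carbinols still need different acyl groups.
- Comparison: for C8 and C9 this plan is the better one, since it is enzyme-controlled where the chosen route depends on substrate control in a mobile ring (steps 15 and 21). For everything else it is weaker, because the chosen key step builds the medium ring, the trans olefin and C6/C7 together. Mechanistically it is mild and neutral but needs fermentation, whereas the oxy-Cope step needs only a base. It equals the chosen key step in stereocentres made (two), but opening the template, attaching C1–C7 and closing a ten-membered ring end to end would make the route clearly longer.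

Alternative 2: The cut is at C3–C4 and O–C5. The Grignard reagent A4 (C1–C3) would add to the methyl ketone of the α-chloro ketone A3 (C4–C8 with C15); the magnesium alkoxide would then displace chloride at C5 with inversion and close the epoxide of A5.
- In favour: the quaternary C4 and the trans epoxide would be fixed early under acyclic (Cornforth dipole) control, independent of any ring conformation, in a convergent step that forms two bonds.
- Against: no carbocycle is formed. The sensitive epoxide would have to survive ring closure, C8/C9 chemistry, two esterifications and lactonisation. A3 itself needs an enantioselective synthesis of two centres. Face selectivity in additions to α-chloro methyl ketones can be modest. The ten-membered ring would have to be closed end to end against strain and entropy.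
- Comparison: for C4/C5 the alternative is the better plan, because it does not rely on face selection in step 25; it is equal in stereocentres handled per step. It leaves the ring, C7–C9 and both olefin geometries open. Its mechanism (polar addition, then SN2) is predictable but cryogenic. The chosen plan needs only one final step for the epoxide and gets ring, olefin and two centres from one rearrangement, so it is shorter overall.

Alternative 3: The cut is at C5–C6 and O–C12. CrCl2 with catalytic NiCl2 would add the E alkenyl iodide of the seco aldehyde A6 to its C6 aldehyde (Nozaki–Hiyama–Kishi reaction); the chromium alkoxide would then attack the C12 methyl ester and give lactone A7.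
- In favour: ring and lactone would close in one operation, the E geometry of C4=C5 is carried in from the iodide, the chromium reagent tolerates esters and silyl ethers, and with O8 and the C9 acetate in place the end game is short.
- Against: this is an end-to-end closure of a strained ten-membered ring, needing high dilution and a large excess of chromium salt. The C6 configuration, and with it the trans lactone, would rest on 1,2-induction from C7 in a macrocyclic transition state of uncertain shape. C7 of A6 is α to an aldehyde and allylic to an acrylate, so epimerisation and olefin migration threaten. A6 needs an acyclic, fully stereocontrolled synthesis of C7–C9 and of the trisubstituted enoate geometry.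
- Comparison: the alternative is better in one respect, since the lactone arrives together with the ring (steps 23 and 24 here), and it is equal in rings formed. The chosen step closes the ring by ring expansion without entropic cost and relays C6/C7 through a chair, where the alternative depends on diastereoselective addition. The alternative is shorter after ring closure but longer before it.

Key step: step 14

## Route

Step 1
Reactants: 1 2-methylcyclohexanone
Product: 2 trimethyl[(2-methylcyclohex-1-en-1-yl)oxy]silane
Conditions: Me3SiCl, NaI, Et3N, MeCN, rt; distillation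
Reagents that add atoms: chlorotrimethylsilane, C[Si](C)(C)Cl
Why: Soft enolisation with iodotrimethylsilane made in situ equilibrates to the more substituted enol ether (thermodynamic silyl enol ether formation); the minor regioisomer is removed by distillation or later as the regioisomeric allyl ketone.

Step 2
Reactants: 2 trimethyl[(2-methylcyclohex-1-en-1-yl)oxy]silane; 3 diallyl carbonate
Product: 4 (S)-2-allyl-2-methylcyclohexanone
Conditions: Pd2(dba)3 (2.5 mol %), (S)-t-BuPHOX (6 mol %), Bu4N[Ph3SiF2] (35 mol %), THF, 25 °C
Reagents that add atoms: none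
Why: Fluoride releases the tetrasubstituted enolate, which combines with the π-allylpalladium complex of the chiral phosphinooxazoline (enantioselective allylic alkylation of Tsuji type); the (S)-ligand is the one associated with the (S)-ketone, so C4 is set here.

Step 3
Reactants: 4 (S)-2-allyl-2-methylcyclohexanone
Product: 5 (S)-2-methyl-2-[(E)-prop-1-en-1-yl]cyclohexanone
Conditions: PdCl2(MeCN)2 (5 mol %), toluene, 80 °C
Reagents that add atoms: none
Why: A palladium-mediated 1,3-hydrogen shift moves the terminal olefin one position toward the ring, where the quaternary carbon stops it (olefin isomerisation); the E/Z ratio is irrelevant because the olefin is cleaved in step 4.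

Step 4
Reactants: 5 (S)-2-methyl-2-[(E)-prop-1-en-1-yl]cyclohexanone
Product: 7 (S)-1-methyl-2-oxocyclohexane-1-carbaldehyde, via ozonide 6 (not isolated)
Conditions: O3, CH2Cl2, −78 °C; PPh3, −78 °C → rt; used crude
Reagents that add atoms: ozone, [O-][O+]=O
Why: Ozonolysis with reductive work-up cleaves the electron-rich propenyl group and spares the ketone; no hydrogen lies between the two carbonyls, so C4 cannot epimerise, and the aldehyde is used at once to avoid deformylation.

Step 5
Reactants: 7 (S)-1-methyl-2-oxocyclohexane-1-carbaldehyde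
Product: 8 (S)-2-[(E)-2-iodoethenyl]-2-methylcyclohexanone
Conditions: CrCl2 (6 equiv), CHI3 (2 equiv), THF, 0 °C → rt
Reagents that add atoms: iodoform, IC(I)I
Why: Takai olefination: the gem-dichromium species from iodoform adds to the aldehyde much faster than to the hindered ketone, and anti elimination should give the E alkenyl iodide.

Step 6
Reactants: 8 (S)-2-[(E)-2-iodoethenyl]-2-methylcyclohexanone; 9 4-methoxybenzyl alcohol
Product: 10 (S)-2-{(E)-2-[(4-methoxyphenyl)methoxy]ethenyl}-2-methylcyclohexanone
Conditions: CuI (10 mol %), 3,4,7,8-tetramethyl-1,10-phenanthroline (20 mol %), Cs2CO3, toluene, 80 °C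
Reagents that add atoms: none
Why: Copper-catalysed Ullmann-type C–O coupling of an alkenyl iodide with a primary alcohol proceeds with retention of olefin geometry, giving the E enol ether the chair needs; the E iodide cannot be O-vinylated intramolecularly by the ketone enolate.

Step 7
Reactants: 10 (S)-2-{(E)-2-[(4-methoxyphenyl)methoxy]ethenyl}-2-methylcyclohexanone
Product: 12 (2S)-6-hydroxy-2-{(E)-2-[(4-methoxyphenyl)methoxy]ethenyl}-2-methylcyclohexanone (both C6 epimers), via potassium enolate 11 (not isolated)
Conditions: KN(SiMe3)2, THF, −78 °C; 2-(phenylsulfonyl)-3-phenyloxaziridine, −78 °C; AcOH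
Reagents that add atoms: 2-(phenylsulfonyl)-3-phenyloxaziridine, O=S(=O)(c1ccccc1)N1OC1c1ccccc1
Why: The quaternary C4 leaves C10 as the only enolisable position; enolate 11 is oxidised by the N-sulfonyloxaziridine (enolate hydroxylation), and the new carbinol centre does not matter because it is oxidised in step 8.

Step 8
Reactants: 12 (2S)-6-hydroxy-2-{(E)-2-[(4-methoxyphenyl)methoxy]ethenyl}-2-methylcyclohexanone
Product: 13 (6S)-2-hydroxy-6-{(E)-2-[(4-methoxyphenyl)methoxy]ethenyl}-6-methylcyclohex-2-en-1-one
Conditions: Dess–Martin periodinane, NaHCO3, CH2Cl2, 0 °C → rt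
Reagents that add atoms: none
Why: Buffered oxidation of the α-ketol gives the 1,2-dione, which can enolise only toward C1 and should rest as the diosphenol; no electrophilic halogen is used, so the enol ether arm survives.

Step 9
Reactants: 13 (6S)-2-hydroxy-6-{(E)-2-[(4-methoxyphenyl)methoxy]ethenyl}-6-methylcyclohex-2-en-1-one
Product: 14 (5S)-5-{(E)-2-[(4-methoxyphenyl)methoxy]ethenyl}-5-methyl-6-oxocyclohex-1-en-1-yl trifluoromethanesulfonate
Conditions: PhNTf2, Et3N, DMAP (cat.), CH2Cl2, 0 °C → rt
Reagents that add atoms: N-phenylbis(trifluoromethanesulfonimide), O=S(=O)(N(c1ccccc1)S(=O)(=O)C(F)(F)F)C(F)(F)F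
Why: The acidic enol is O-sulfonylated by a mild triflyl donor (enol triflate formation), giving an α-sulfonyloxy enone as the C10 handle in place of an α-halo enone.

Step 10
Reactants: 15 2-bromoprop-2-en-1-ol; 16 4-methoxybenzyl chloride
Product: 17 1-{[(2-bromoprop-2-en-1-yl)oxy]methyl}-4-methoxybenzene
Conditions: NaH, Bu4NI (cat.), THF/DMF, 0 °C → rt
Reagents that add atoms: none
Why: Williamson ether synthesis; the alkoxide is benzylated faster than the vinyl bromide can eliminate at this temperature.

Step 11
Reactants: 17 1-{[(2-bromoprop-2-en-1-yl)oxy]methyl}-4-methoxybenzene; 18 (E)-1,2-bis(tributylstannyl)ethene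
Product: 19 tributyl[(1E)-3-{[(4-methoxyphenyl)methoxy]methyl}buta-1,3-dien-1-yl]stannane
Conditions: Pd(PPh3)4 (5 mol %), 18 (2.5 equiv), toluene, 90 °C
Reagents that add atoms: none
Why: Stille coupling of the alkenyl bromide with one tin terminus of 18, used in excess to suppress double coupling, transfers the E geometry unchanged.

Step 12
Reactants: 14 (5S)-5-{(E)-2-[(4-methoxyphenyl)methoxy]ethenyl}-5-methyl-6-oxocyclohex-1-en-1-yl trifluoromethanesulfonate; 19 tributyl[(1E)-3-{[(4-methoxyphenyl)methoxy]methyl}buta-1,3-dien-1-yl]stannane
Product: 21 (5S,6R)-6-hydroxy-6-[(1E)-3-{[(4-methoxyphenyl)methoxy]methyl}buta-1,3-dien-1-yl]-5-{(E)-2-[(4-methoxyphenyl)methoxy]ethenyl}-5-methylcyclohex-1-en-1-yl trifluoromethanesulfonate, via dienyllithium 20 (not isolated)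
Conditions: 19, n-BuLi, THF, −78 °C; then 14, −78 °C; aq. NH4Cl
Reagents that add atoms: none
Why: Tin–lithium exchange gives 20 with retention, and 20 adds 1,2 to the ketone, which the α-sulfonyloxy group activates (organolithium carbonyl addition). By the Felkin–Anh model the nucleophile should enter anti to the alkenyl arm on C4 (the better σ-acceptor, compared with methyl), placing the two arms trans and OH/C15 trans-diaxial; at −78 °C the enol triflate should not be attacked.

Step 13
Reactants: 21 (5S,6R)-6-hydroxy-6-[(1E)-3-{[(4-methoxyphenyl)methoxy]methyl}buta-1,3-dien-1-yl]-5-{(E)-2-[(4-methoxyphenyl)methoxy]ethenyl}-5-methylcyclohex-1-en-1-yl trifluoromethanesulfonate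
Product: 22 methyl (5S,6R)-6-hydroxy-6-[(1E)-3-{[(4-methoxyphenyl)methoxy]methyl}buta-1,3-dien-1-yl]-5-{(E)-2-[(4-methoxyphenyl)methoxy]ethenyl}-5-methylcyclohex-1-ene-1-carboxylate
Conditions: Pd(PPh3)4 (5 mol %), CO (1 atm), MeOH, Et3N, DMF, 50 °C
Reagents that add atoms: carbon monoxide, [C-]#[O+]; methanol, CO
Why: Oxidative addition of zerovalent palladium into the alkenyl triflate, CO insertion and methanolysis give the enoate (palladium-catalysed alkoxycarbonylation); methanol as co-solvent outcompetes the neighbouring tertiary hydroxyl, whose attack would need a strained β-lactone.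

Step 14
Reactants: 22 methyl (5S,6R)-6-hydroxy-6-[(1E)-3-{[(4-methoxyphenyl)methoxy]methyl}buta-1,3-dien-1-yl]-5-{(E)-2-[(4-methoxyphenyl)methoxy]ethenyl}-5-methylcyclohex-1-ene-1-carboxylate
Product: 25 methyl (4E,6R,7S)-6,12-bis[(4-methoxyphenyl)methoxy]-9-oxogermacra-1(10),4,11(13)-trien-14-oate (ring-cis C1=C10), via potassium alkoxide 23 (not isolated), via potassium enolate 24 (not isolated)
Conditions: KN(SiMe3)2 (1.1 equiv), 18-crown-6 (1.2 equiv), THF (0.01 M), −78 → 20 °C; AcOH in THF, −78 °C
Reagents that add atoms: none
Why: Deprotonation gives alkoxide 23, whose crown-separated ion pair weakens the C4–C9 bond and triggers a concerted [3,3] sigmatropic shift in which C6–C7 forms as C4–C9 breaks; the closest known reaction type is the anionic oxy-Cope ring expansion of trans-1,2-dialkenylcyclohexanols to cyclodec-5-enones. The ten-membered ring is thus closed by four-atom ring expansion of the cyclohexene and not by end-to-end cyclisation, so there is no dilution-dependent entropy penalty and C10=C1 stays ring-cis. With the arms trans, the only chair has both ring residues (C3 and C10) equatorial and O−/C15 axial; equatorial C3 becomes trans to C6, which gives the E C4=C5 bond. C6 and C7 are the new stereocentres: the E enol ether places its oxygen and the E diene places C11 equatorial, so H6 and H7 come out anti, and the absolute sense is relayed from (5S,6R)-22 through the chair to 6R,7S in 25. The step needs chair over boat (secured by the trans arrangement), geometric purity of both arms (secured in steps 5, 6, 11 and 12), and the shift through C7=C8 instead of the ring olefin (which would need a bicyclo[2.2.2] transition state). Enolate 24 is protonated at −78 °C with acetic acid so that the doubly activated C1=C10 of 25 never meets free alkoxide or amide.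

Step 15
Reactants: 25 methyl (4E,6R,7S)-6,12-bis[(4-methoxyphenyl)methoxy]-9-oxogermacra-1(10),4,11(13)-trien-14-oate
Product: 27 methyl (4E,6R,7R,8R)-8-hydroxy-6,12-bis[(4-methoxyphenyl)methoxy]-9-oxogermacra-1(10),4,11(13)-trien-14-oate, via sodium enolate 26 (not isolated)
Conditions: NaN(SiMe3)2 (1.05 equiv), THF, −78 °C, 25 added to the base; 2-(phenylsulfonyl)-3-phenyloxaziridine, −78 °C; AcOH
Reagents that add atoms: 2-(phenylsulfonyl)-3-phenyloxaziridine, O=S(=O)(c1ccccc1)N1OC1c1ccccc1
Why: Inverse addition to the hindered sodium amide at −78 °C should remove a C8 proton kinetically (α′-deprotonation of an enone) and give sodium enolate 26, expected in the ring-trans C8=C9 geometry that keeps C7 and C10 apart; this contact ion pair takes oxygen from the N-sulfonyloxaziridine (enolate hydroxylation) and is less prone than a crown-separated enolate to add to the sulfonimine by-product. Oxygen should enter on the outer face of the enolate, opposite the C6–C7 ring bond and the transannular C4=C5, which gives 8R with H8 anti to H7.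

Step 16
Reactants: 28 angelic acid
Product: 29 (Z)-2-methylbut-2-en-1-ol
Conditions: LiAlH4, Et2O, 0 °C
Reagents that add atoms: none
Why: Hydride reduction of the acid to the allylic alcohol does not touch or isomerise the trisubstituted Z olefin.

Step 17
Reactants: 29 (Z)-2-methylbut-2-en-1-ol
Product: 30 [(2R,3S)-2,3-dimethyloxiran-2-yl]methanol
Conditions: Ti(OiPr)4 (10 mol %), D-(−)-diethyl tartrate (12 mol %), t-BuOOH, 4 Å molecular sieves, CH2Cl2, −20 °C
Reagents that add atoms: tert-butyl hydroperoxide, CC(C)(C)OO
Why: Catalytic Sharpless asymmetric epoxidation: the titanium tartrate complex delivers oxygen to one face of the allylic alcohol, D-(−)-tartrate being the enantiomer that leads to the (2R,3S) epoxide, and the cis relationship of the C3 methyl and CH2OH is kept.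

Step 18
Reactants: 30 [(2R,3S)-2,3-dimethyloxiran-2-yl]methanol
Product: 31 (2S,3S)-2,3-dimethyloxirane-2-carboxylic acid
Conditions: TEMPO (10 mol %), PhI(OAc)2 (2.2 equiv), MeCN/H2O, 0 °C → rt
Reagents that add atoms: water, O
Why: Oxoammonium oxidation of the primary alcohol through the aldehyde hydrate to the acid leaves the epoxide intact; the C2 descriptor changes by the CIP rule only.

Step 19
Reactants: 31 (2S,3S)-2,3-dimethyloxirane-2-carboxylic acid
Product: 32 (2R,3R)-3-chloro-2-hydroxy-2-methylbutanoic acid
Conditions: HCl (4 M in 1,4-dioxane), 0 °C → rt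
Reagents that add atoms: hydrogen chloride, Cl
Why: Acid-promoted SN2 epoxide opening: chloride attacks C3 with inversion because C2 is fully substituted and its ionisation is disfavoured by the carboxyl group, so Cl and OH end up anti (2R,3R); the low temperature avoids decarboxylation of the glycidic acid.

Step 20
Reactants: 27 methyl (4E,6R,7R,8R)-8-hydroxy-6,12-bis[(4-methoxyphenyl)methoxy]-9-oxogermacra-1(10),4,11(13)-trien-14-oate; 32 (2R,3R)-3-chloro-2-hydroxy-2-methylbutanoic acid
Product: 36 methyl (4E,6R,7S,8R)-8-{[(2R,3R)-3-chloro-2-hydroxy-2-methylbutanoyl]oxy}-6,12-bis[(4-methoxyphenyl)methoxy]-9-oxogermacra-1(10),4,11(13)-trien-14-oate, via bis-silyl derivative 33 (not isolated), via silyloxy acid chloride 34 (not isolated), via silyl ether 35 (not isolated)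
Conditions: 32, Me3SiCl, pyridine, CH2Cl2, 0 °C; (COCl)2, DMF (cat.), 0 °C, evaporate; 27, pyridine, DMAP, CH2Cl2, 0 °C → rt; citric acid, MeOH, 0 °C
Reagents that add atoms: none
Why: Transient bis-silylation masks the tertiary hydroxyl, the silyl ester is converted into the acid chloride under neutral conditions, and this acylates the hindered C8 hydroxyl with DMAP catalysis (acyl chloride esterification); mild acidic methanolysis then removes the tertiary silyl ether. No base strong enough to enolise C8 or to close the chlorohydrin is present.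

Step 21
Reactants: 36 methyl (4E,6R,7S,8R)-8-{[(2R,3R)-3-chloro-2-hydroxy-2-methylbutanoyl]oxy}-6,12-bis[(4-methoxyphenyl)methoxy]-9-oxogermacra-1(10),4,11(13)-trien-14-oate
Product: 37 methyl (4E,6R,7S,8R,9S)-8-{[(2R,3R)-3-chloro-2-hydroxy-2-methylbutanoyl]oxy}-9-hydroxy-6,12-bis[(4-methoxyphenyl)methoxy]germacra-1(10),4,11(13)-trien-14-oate
Conditions: NaBH4, CeCl3·7H2O, MeOH/THF, −78 °C
Reagents that add atoms: none
Why: Luche reduction: cerium-activated borohydride attacks the ketone 1,2 and not the doubly activated olefin. With the C8–O bond held near the carbonyl plane by cation bridging of the two oxygens, C7 and the ring shield one face, and hydride should enter past H8 from the outer face, giving 9S with both oxygens on the same ring face.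

Step 22
Reactants: 37 methyl (4E,6R,7S,8R,9S)-8-{[(2R,3R)-3-chloro-2-hydroxy-2-methylbutanoyl]oxy}-9-hydroxy-6,12-bis[(4-methoxyphenyl)methoxy]germacra-1(10),4,11(13)-trien-14-oate
Product: 38 methyl (4E,6R,7S,8R,9S)-9-acetoxy-8-{[(2R,3R)-3-chloro-2-hydroxy-2-methylbutanoyl]oxy}-6,12-bis[(4-methoxyphenyl)methoxy]germacra-1(10),4,11(13)-trien-14-oate
Conditions: Ac2O (1.5 equiv), pyridine, DMAP (cat.), CH2Cl2, 0 °C
Reagents that add atoms: acetic anhydride, CC(=O)OC(C)=O
Why: The secondary allylic alcohol is acetylated (acylation) under conditions that leave the hindered tertiary α-hydroxy ester untouched; acetylating promptly also closes the window for acyl migration from O8.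

Step 23
Reactants: 38 methyl (4E,6R,7S,8R,9S)-9-acetoxy-8-{[(2R,3R)-3-chloro-2-hydroxy-2-methylbutanoyl]oxy}-6,12-bis[(4-methoxyphenyl)methoxy]germacra-1(10),4,11(13)-trien-14-oate
Product: 39 methyl (4E,6R,7S,8R,9S)-9-acetoxy-8-{[(2R,3R)-3-chloro-2-hydroxy-2-methylbutanoyl]oxy}-6,12-dihydroxygermacra-1(10),4,11(13)-trien-14-oate
Conditions: DDQ (3 equiv), CH2Cl2/pH 7 buffer, 0 °C
Reagents that add atoms: none
Why: Oxidative cleavage of both 4-methoxybenzyl ethers by hydride abstraction and hydrolysis of the oxocarbenium ions; the buffered two-phase medium protects the esters and the tertiary chlorohydrin.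

Step 24
Reactants: 39 methyl (4E,6R,7S,8R,9S)-9-acetoxy-8-{[(2R,3R)-3-chloro-2-hydroxy-2-methylbutanoyl]oxy}-6,12-dihydroxygermacra-1(10),4,11(13)-trien-14-oate
Product: 42 methyl (4E,6R,7S,8R,9S)-9-acetoxy-8-{[(2R,3R)-3-chloro-2-hydroxy-2-methylbutanoyl]oxy}germacra-1(10),4,11(13)-trien-12,6-olid-14-oate, via enal 40 (not isolated), via lactol 41 (not isolated)
Conditions: TEMPO (20 mol %), PhI(OAc)2 (3 equiv), CH2Cl2, rt
Reagents that add atoms: none
Why: The oxoammonium salt oxidises the primary allylic alcohol selectively to enal 40, the C6 hydroxyl closes to lactol 41, and a second oxidation gives the lactone (oxidative lactonisation of a 2-methylene-1,4-diol); the trans ring fusion follows from the 6,7-configuration fixed in step 14.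

Step 25
Reactants: 42 methyl (4E,6R,7S,8R,9S)-9-acetoxy-8-{[(2R,3R)-3-chloro-2-hydroxy-2-methylbutanoyl]oxy}germacra-1(10),4,11(13)-trien-12,6-olid-14-oate
Product: 43 methyl (4R,5R,6S,7R,8R,9S)-9-acetoxy-8-{[(2R,3R)-3-chloro-2-hydroxy-2-methylbutanoyl]oxy}-4,5-epoxygermacra-1(10),11(13)-dien-12,6-olid-14-oate (the target)
Conditions: mCPBA, NaHCO3, CH2Cl2, 0 °C
Reagents that add atoms: 3-chloroperoxybenzoic acid, OOC(=O)c1cccc(Cl)c1
Why: Prilezhaev epoxidation: the peracid attacks the only electron-rich olefin, C4=C5, and leaves the enoate and the methylene lactone. In the lactone-locked ring the inner face of the E olefin is closed by the ring, so oxygen should add from the outer face and give 4R,5R.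

## Compound list

1 | 2-methylcyclohexanone | CC1CCCCC1=O | starting material
2 | trimethyl[(2-methylcyclohex-1-en-1-yl)oxy]silane | CC1=C(O[Si](C)(C)C)CCCC1 | intermediate
3 | diallyl carbonate | C=CCOC(=O)OCC=C | starting material
4 | (S)-2-allyl-2-methylcyclohexanone | C=CC[C@]1(C)CCCCC1=O | intermediate
5 | (S)-2-methyl-2-[(E)-prop-1-en-1-yl]cyclohexanone | C/C=C/[C@]1(C)CCCCC1=O | intermediate
6 | 3-methyl-5-[(1S)-1-methyl-2-oxocyclohexyl]-1,2,4-trioxolane (ozonide of 5) | C[C@@]1(C2OOC(C)O2)CCCCC1=O | intermediate (not isolated)
7 | (S)-1-methyl-2-oxocyclohexane-1-carbaldehyde | O=C[C@]1(C)CCCCC1=O | intermediate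
8 | (S)-2-[(E)-2-iodoethenyl]-2-methylcyclohexanone | I/C=C/[C@]1(C)CCCCC1=O | intermediate
9 | 4-methoxybenzyl alcohol | COc1ccc(CO)cc1 | starting material
10 | (S)-2-{(E)-2-[(4-methoxyphenyl)methoxy]ethenyl}-2-methylcyclohexanone | COc1ccc(CO/C=C/[C@]2(C)CCCCC2=O)cc1 | intermediate
11 | potassium enolate of 10 (C9–O−, C9=C10) | COc1ccc(CO/C=C/[C@]2(C)CCCC=C2[O-])cc1.[K+] | intermediate (not isolated)
12 | (2S)-6-hydroxy-2-{(E)-2-[(4-methoxyphenyl)methoxy]ethenyl}-2-methylcyclohexanone, both C6 epimers | COc1ccc(CO/C=C/[C@]2(C)CCCC(O)C2=O)cc1 | intermediate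
13 | (6S)-2-hydroxy-6-{(E)-2-[(4-methoxyphenyl)methoxy]ethenyl}-6-methylcyclohex-2-en-1-one | COc1ccc(CO/C=C/[C@]2(C)CCC=C(O)C2=O)cc1 | intermediate
14 | (5S)-5-{(E)-2-[(4-methoxyphenyl)methoxy]ethenyl}-5-methyl-6-oxocyclohex-1-en-1-yl trifluoromethanesulfonate | COc1ccc(CO/C=C/[C@]2(C)CCC=C(OS(=O)(=O)C(F)(F)F)C2=O)cc1 | intermediate
15 | 2-bromoprop-2-en-1-ol (2-bromoallyl alcohol) | OCC(Br)=C | starting material
16 | 4-methoxybenzyl chloride | COc1ccc(CCl)cc1 | starting material
17 | 1-{[(2-bromoprop-2-en-1-yl)oxy]methyl}-4-methoxybenzene | C=C(Br)COCc1ccc(OC)cc1 | intermediate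
18 | (E)-1,2-bis(tributylstannyl)ethene | CCCC[Sn](CCCC)(CCCC)/C=C/[Sn](CCCC)(CCCC)CCCC | starting material
19 | tributyl[(1E)-3-{[(4-methoxyphenyl)methoxy]methyl}buta-1,3-dien-1-yl]stannane | CCCC[Sn](CCCC)(CCCC)/C=C/C(=C)COCc1ccc(OC)cc1 | intermediate
20 | [(1E)-3-{[(4-methoxyphenyl)methoxy]methyl}buta-1,3-dien-1-yl]lithium | [Li]/C=C/C(=C)COCc1ccc(OC)cc1 | intermediate (not isolated)
21 | (5S,6R)-6-hydroxy-6-[(1E)-3-{[(4-methoxyphenyl)methoxy]methyl}buta-1,3-dien-1-yl]-5-{(E)-2-[(4-methoxyphenyl)methoxy]ethenyl}-5-methylcyclohex-1-en-1-yl trifluoromethanesulfonate (arms trans) | O[C@@]1(/C=C/C(=C)COCc2ccc(OC)cc2)C(OS(=O)(=O)C(F)(F)F)=CCC[C@@]1(C)/C=C/OCc1ccc(OC)cc1 | intermediate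
22 | methyl (5S,6R)-6-hydroxy-6-[(1E)-3-{[(4-methoxyphenyl)methoxy]methyl}buta-1,3-dien-1-yl]-5-{(E)-2-[(4-methoxyphenyl)methoxy]ethenyl}-5-methylcyclohex-1-ene-1-carboxylate (arms trans; precursor of the key step) | O[C@@]1(/C=C/C(=C)COCc2ccc(OC)cc2)C(C(=O)OC)=CCC[C@@]1(C)/C=C/OCc1ccc(OC)cc1 | intermediate
23 | potassium alkoxide of 22 | [K+].[O-][C@@]1(/C=C/C(=C)COCc2ccc(OC)cc2)C(C(=O)OC)=CCC[C@@]1(C)/C=C/OCc1ccc(OC)cc1 | intermediate (not isolated)
24 | potassium enolate of 25 (C8=C9, O− cis to C7) | [K+].[O-]/C1=C\[C@@H](C(=C)COCc2ccc(OC)cc2)[C@H](OCc2ccc(OC)cc2)/C=C(\C)CC/C=C1/C(=O)OC | intermediate (not isolated)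
25 | methyl (4E,6R,7S)-6,12-bis[(4-methoxyphenyl)methoxy]-9-oxogermacra-1(10),4,11(13)-trien-14-oate (ring-cis C1=C10; product of the key step) | O=C1C[C@@H](C(=C)COCc2ccc(OC)cc2)[C@H](OCc2ccc(OC)cc2)/C=C(\C)CC/C=C1/C(=O)OC | intermediate
26 | sodium enolate of 25 (C8=C9, O− cis to C7) | [Na+].[O-]/C1=C\[C@@H](C(=C)COCc2ccc(OC)cc2)[C@H](OCc2ccc(OC)cc2)/C=C(\C)CC/C=C1/C(=O)OC | intermediate (not isolated)
27 | methyl (4E,6R,7R,8R)-8-hydroxy-6,12-bis[(4-methoxyphenyl)methoxy]-9-oxogermacra-1(10),4,11(13)-trien-14-oate | O=C1[C@H](O)[C@@H](C(=C)COCc2ccc(OC)cc2)[C@H](OCc2ccc(OC)cc2)/C=C(\C)CC/C=C1/C(=O)OC | intermediate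
28 | angelic acid, (Z)-2-methylbut-2-enoic acid | C/C=C(/C)C(=O)O | starting material
29 | (Z)-2-methylbut-2-en-1-ol | C/C=C(/C)CO | intermediate
30 | [(2R,3S)-2,3-dimethyloxiran-2-yl]methanol | C[C@@H]1O[C@]1(C)CO | intermediate
31 | (2S,3S)-2,3-dimethyloxirane-2-carboxylic acid | C[C@@H]1O[C@]1(C)C(=O)O | intermediate
32 | (2R,3R)-3-chloro-2-hydroxy-2-methylbutanoic acid | OC(=O)[C@@](C)(O)[C@@H](C)Cl | intermediate
33 | trimethylsilyl (2R,3R)-3-chloro-2-methyl-2-[(trimethylsilyl)oxy]butanoate | C[Si](C)(C)OC(=O)[C@@](C)(O[Si](C)(C)C)[C@@H](C)Cl | intermediate (not isolated)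
34 | (2S,3R)-3-chloro-2-methyl-2-[(trimethylsilyl)oxy]butanoyl chloride (same spatial arrangement as 32; C2 descriptor changes by the CIP rule) | ClC(=O)[C@@](C)(O[Si](C)(C)C)[C@@H](C)Cl | intermediate (not isolated)
35 | methyl (4E,6R,7S,8R)-8-{[(2R,3R)-3-chloro-2-methyl-2-(trimethylsilyloxy)butanoyl]oxy}-6,12-bis[(4-methoxyphenyl)methoxy]-9-oxogermacra-1(10),4,11(13)-trien-14-oate | O=C1[C@H](OC(=O)[C@@](C)(O[Si](C)(C)C)[C@@H](C)Cl)[C@@H](C(=C)COCc2ccc(OC)cc2)[C@H](OCc2ccc(OC)cc2)/C=C(\C)CC/C=C1/C(=O)OC | intermediate (not isolated)
36 | methyl (4E,6R,7S,8R)-8-{[(2R,3R)-3-chloro-2-hydroxy-2-methylbutanoyl]oxy}-6,12-bis[(4-methoxyphenyl)methoxy]-9-oxogermacra-1(10),4,11(13)-trien-14-oate | O=C1[C@H](OC(=O)[C@@](C)(O)[C@@H](C)Cl)[C@@H](C(=C)COCc2ccc(OC)cc2)[C@H](OCc2ccc(OC)cc2)/C=C(\C)CC/C=C1/C(=O)OC | intermediate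
37 | methyl (4E,6R,7S,8R,9S)-8-{[(2R,3R)-3-chloro-2-hydroxy-2-methylbutanoyl]oxy}-9-hydroxy-6,12-bis[(4-methoxyphenyl)methoxy]germacra-1(10),4,11(13)-trien-14-oate | O[C@@H]1[C@H](OC(=O)[C@@](C)(O)[C@@H](C)Cl)[C@@H](C(=C)COCc2ccc(OC)cc2)[C@H](OCc2ccc(OC)cc2)/C=C(\C)CC/C=C1/C(=O)OC | intermediate
38 | methyl (4E,6R,7S,8R,9S)-9-acetoxy-8-{[(2R,3R)-3-chloro-2-hydroxy-2-methylbutanoyl]oxy}-6,12-bis[(4-methoxyphenyl)methoxy]germacra-1(10),4,11(13)-trien-14-oate | CC(=O)O[C@@H]1[C@H](OC(=O)[C@@](C)(O)[C@@H](C)Cl)[C@@H](C(=C)COCc2ccc(OC)cc2)[C@H](OCc2ccc(OC)cc2)/C=C(\C)CC/C=C1/C(=O)OC | intermediate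
39 | methyl (4E,6R,7S,8R,9S)-9-acetoxy-8-{[(2R,3R)-3-chloro-2-hydroxy-2-methylbutanoyl]oxy}-6,12-dihydroxygermacra-1(10),4,11(13)-trien-14-oate | CC(=O)O[C@@H]1[C@H](OC(=O)[C@@](C)(O)[C@@H](C)Cl)[C@@H](C(=C)CO)[C@H](O)/C=C(\C)CC/C=C1/C(=O)OC | intermediate
40 | methyl (4E,6R,7S,8R,9S)-9-acetoxy-8-{[(2R,3R)-3-chloro-2-hydroxy-2-methylbutanoyl]oxy}-6-hydroxy-12-oxogermacra-1(10),4,11(13)-trien-14-oate | CC(=O)O[C@@H]1[C@H](OC(=O)[C@@](C)(O)[C@@H](C)Cl)[C@@H](C(=C)C=O)[C@H](O)/C=C(\C)CC/C=C1/C(=O)OC | intermediate (not isolated)
41 | methyl (4E,6R,7S,8R,9S)-9-acetoxy-8-{[(2R,3R)-3-chloro-2-hydroxy-2-methylbutanoyl]oxy}-6,12-epoxy-12-hydroxygermacra-1(10),4,11(13)-trien-14-oate (lactol, both C12 epimers) | C1C/C=C(C(=O)OC)\[C@H](OC(C)=O)[C@H](OC(=O)[C@@](C)(O)[C@@H](C)Cl)[C@@H]2[C@H](OC(O)C2=C)/C=C1\C | intermediate (not isolated)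
42 | methyl (4E,6R,7S,8R,9S)-9-acetoxy-8-{[(2R,3R)-3-chloro-2-hydroxy-2-methylbutanoyl]oxy}germacra-1(10),4,11(13)-trien-12,6-olid-14-oate | C1C/C=C(C(=O)OC)\[C@H](OC(C)=O)[C@H](OC(=O)[C@@](C)(O)[C@@H](C)Cl)[C@@H]2[C@H](OC(=O)C2=C)/C=C1\C | intermediate
43 | methyl (4R,5R,6S,7R,8R,9S)-9-acetoxy-8-{[(2R,3R)-3-chloro-2-hydroxy-2-methylbutanoyl]oxy}-4,5-epoxygermacra-1(10),11(13)-dien-12,6-olid-14-oate (CNP0185503.5) | C=C1C(=O)O[C@H]2[C@H]1[C@@H](OC(=O)[C@@](C)(O)[C@@H](C)Cl)[C@@H](OC(C)=O)/C(C(=O)OC)=C\CC[C@@]1(C)O[C@H]21 | target

## Step count and least certain steps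

Total: 25 steps. Longest linear sequence: 19 steps (1–9, 12–15, 20–25). Side branches: the dienylstannane (steps 10 and 11) and the side-chain acid (steps 16–19).

Step 14 (key step). The most likely failure is base-induced loss of material: the tertiary alkoxide next to an acrylate, or the doubly activated olefin of the product, may undergo conjugate addition or oligomerisation, or a boat pathway may compete and erode C6/C7 control. The fallback is the neutral, thermal variant. It sets out from 22, which is O-silylated with N-(trimethylsilyl)imidazole to the trimethylsilyl ether F1. Heating F1 in toluene in a sealed vessel at about 180 °C should give, by the siloxy-Cope rearrangement, the trimethylsilyl enol ether F2. Mild acidic methanolysis (citric acid, MeOH) of F2 comes back to the route at 25.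

Step 12. The most likely failure is poor facial discrimination, because methyl and the alkenyl arm on C4 differ little in size, so cis and trans dialkenyl carbinols may form together; attack of the organolithium at sulfur of the triflate is a second risk. The fallback replaces the bulky dienyl nucleophile by the smallest sp nucleophile, whose trajectory is governed by the antiperiplanar alkenyl arm, and builds the diene afterwards. It sets out from 14, which takes up ethynylmagnesium bromide (CeCl3, THF, −78 °C) to give the ethynyl carbinol triflate F3. Methoxycarbonylation as in step 13 gives the ethynyl carbinol ester F4. Palladium-catalysed hydrostannation (Bu3SnH, PdCl2(PPh3)2) places tin on the terminal carbon and gives the E alkenylstannane F5. Stille coupling of F5 with 17 comes back to the route at 22.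

Step 15. The most likely failure is loss of regio- or geometric control in the enolisation: removal of a C2 proton would give the extended dienolate of the alkylidene β-keto ester, a mixture of C8=C9 enolate geometries would erode the facial preference at C8, and conjugate addition of the amide is also possible. The fallback avoids re-enolisation altogether. It sets out from 22: the oxaziridine is added at −78 °C to the geometrically defined enolate 24 as it is formed in step 14, before any proton source, and the sequence comes back to the route at 27. This fallback makes no new compound (F0).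

Step 21. The most likely failure is hydride delivery to the other face of C9, if the 8-acyloxy group sits perpendicular to the carbonyl on the outer face instead of near its plane; 1,4-reduction and migration of the acyl group from O8 to O9 are lesser risks.

Step 6. The most likely failure is consumption of the enolisable ketone under carbonate at 80 °C (aldol condensation or C-vinylation), protodeiodination, or partial loss of E geometry. The fallback forms the C–O bond oxidatively at room temperature. It sets out from 7, which is olefinated with Cl2CHB(pin), CrCl2 and LiI to the E alkenylboronate F6. Copper-promoted coupling of F6 with 9 (Cu(OAc)2, Et3N, air; Chan–Lam type, retention of geometry) comes back to the route at 10.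

## Further compounds

F1 | step 14 | methyl (5S,6R)-6-[(1E)-3-{[(4-methoxyphenyl)methoxy]methyl}buta-1,3-dien-1-yl]-5-{(E)-2-[(4-methoxyphenyl)methoxy]ethenyl}-5-methyl-6-[(trimethylsilyl)oxy]cyclohex-1-ene-1-carboxylate | C[Si](C)(C)O[C@@]1(/C=C/C(=C)COCc2ccc(OC)cc2)C(C(=O)OC)=CCC[C@@]1(C)/C=C/OCc1ccc(OC)cc1
F2 | step 14 | methyl (4E,6R,7S)-6,12-bis[(4-methoxyphenyl)methoxy]-9-[(trimethylsilyl)oxy]germacra-1(10),4,8,11(13)-tetraen-14-oate (silyl enol ether of 25) | C[Si](C)(C)O/C1=C\[C@@H](C(=C)COCc2ccc(OC)cc2)[C@H](OCc2ccc(OC)cc2)/C=C(\C)CC/C=C1/C(=O)OC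
F3 | step 12 | (5S,6R)-6-ethynyl-6-hydroxy-5-{(E)-2-[(4-methoxyphenyl)methoxy]ethenyl}-5-methylcyclohex-1-en-1-yl trifluoromethanesulfonate | O[C@@]1(C#C)C(OS(=O)(=O)C(F)(F)F)=CCC[C@@]1(C)/C=C/OCc1ccc(OC)cc1
F4 | step 12 | methyl (5S,6R)-6-ethynyl-6-hydroxy-5-{(E)-2-[(4-methoxyphenyl)methoxy]ethenyl}-5-methylcyclohex-1-ene-1-carboxylate | O[C@@]1(C#C)C(C(=O)OC)=CCC[C@@]1(C)/C=C/OCc1ccc(OC)cc1
F5 | step 12 | methyl (5S,6R)-6-hydroxy-5-{(E)-2-[(4-methoxyphenyl)methoxy]ethenyl}-5-methyl-6-[(E)-2-(tributylstannyl)ethenyl]cyclohex-1-ene-1-carboxylate | O[C@@]1(/C=C/[Sn](CCCC)(CCCC)CCCC)C(C(=O)OC)=CCC[C@@]1(C)/C=C/OCc1ccc(OC)cc1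
F0 | step 15 | none | none
F6 | step 6 | (S)-2-methyl-2-[(E)-2-(4,4,5,5-tetramethyl-1,3,2-dioxaborolan-2-yl)ethenyl]cyclohexanone | CC1(C)OB(/C=C/[C@]2(C)CCCCC2=O)OC1(C)C
A1 | alternative 1 | 1-bromo-4-iodobenzene | Brc1ccc(I)cc1
A2 | alternative 1 | (1S,2R)-3-bromo-6-iodocyclohexa-3,5-diene-1,2-diol | IC1=CC=C(Br)[C@H](O)[C@@H]1O
A3 | alternative 2 | (3S,4S)-4-[(tert-butyldimethylsilyl)oxy]-3-chlorohex-5-en-2-one | C=C[C@H](O[Si](C)(C)C(C)(C)C)[C@H](Cl)C(C)=O
A4 | alternative 2 | {3-[(4-methoxyphenyl)methoxy]propyl}magnesium bromide | COc1ccc(COCCC[Mg]Br)cc1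
A5 | alternative 2 | tert-butyl({(1S)-1-[(2R,3R)-3-{3-[(4-methoxyphenyl)methoxy]propyl}-3-methyloxiran-2-yl]prop-2-en-1-yl}oxy)dimethylsilane (C1–C8 fragment) | C=C[C@H](O[Si](C)(C)C(C)(C)C)[C@H]1O[C@]1(C)CCCOCc1ccc(OC)cc1
A6 | alternative 3 | dimethyl 9-acetoxy-8-[(tert-butyldimethylsilyl)oxy]-5-iodo-6-oxo-5,6-secogermacra-1(10),4,11(13)-triene-12,14-dioate (E iodide, ring-cis-type enoate, centres as in the SMILES) | I/C=C(\C)CC/C=C(C(=O)OC)\[C@H](OC(C)=O)[C@H](O[Si](C)(C)C(C)(C)C)[C@H](C=O)C(=C)C(=O)OC
A7 | alternative 3 | methyl 9-acetoxy-8-[(tert-butyldimethylsilyl)oxy]germacra-1(10),4,11(13)-trien-12,6-olid-14-oate (trans lactone, E C4=C5) | C1C/C=C(C(=O)OC)\[C@H](OC(C)=O)[C@H](O[Si](C)(C)C(C)(C)C)[C@@H]2[C@H](OC(=O)C2=C)/C=C1\C
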